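**Plan**

- Retrosynthesis: the four methoxymethyl ethers come off last. The pyranone (ring C) is then cut at O1–C8a and at C4–C4a in one operation, which gives a 3,5-dioxygenated benzyne and the enol of an α-formyl arylacetate.
- Enabling feature: ring A carries O1 on C8a and the C4 carbonyl on the adjacent C4a. The C5 oxygen next to C4a polarises a C4a–C8a aryne so that oxygen enters at C8a and the carbanion appears at C4a, within reach of the ester.
- The enol is cut at C2–C3 (methyl formate), at the aryl–CH2 bond (malonate arylation of an aryl bromide) and at the aryl–C(CH3)2 bond (Claisen rearrangement of a resorcinol prenyl ether). The aryne precursor goes back to phloroglucinol (ortho-bromination, retro-Brook silyl shift, triflation).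
- Forward: the ring A aryne precursor (steps 1–3) and the ring B formyl ester (steps 4–10) are made separately and joined in step 11 with closure of ring C; step 12 deprotects.
- Stereochemistry: the target has no stereocentre. The only geometric element is the Z enol of the formyl ester, held by its internal hydrogen bond, and it vanishes in the aromatic pyranone.

Key step: step 11

Remark: the α-formyl ester is treated as its hydrogen-bonded (Z)-enol; the aldehyde tautomer would give the same enolate under the conditions of the annulation.

**Route**

Step 1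
Reactants: 1 phloroglucinol
Product: 2 3,5-bis(methoxymethoxy)phenol
Conditions: MOMCl (2.0 equiv), i-Pr2NEt, DMF, 0 °C → rt
Reagents that add atoms: chloromethyl methyl ether, COCCl
Why: Williamson-type O-alkylation of the threefold symmetric triol with two equivalents of the chloromethyl ether is statistical, so the bis-ether should be separable by chromatography from the mono- and tris-ethers, which is acceptable for the first step on an inexpensive phenol.

Step 2
Reactants: 2 3,5-bis(methoxymethoxy)phenol
Product: 3 2-bromo-3,5-bis(methoxymethoxy)phenol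
Conditions: NBS (1.0 equiv), CH2Cl2, −78 °C → rt
Reagents that add atoms: N-bromosuccinimide, O=C1CCC(=O)N1Br
Why: Electrophilic aromatic bromination of a phloroglucinol diether is fast at low temperature, and of the two kinds of free position the one between the hydroxyl and an acetal ether is less crowded than the one between the two acetal ethers, so one equivalent of NBS should give mainly the ortho-bromophenol needed for the silyl migration.

Step 3
Reactants: 3 2-bromo-3,5-bis(methoxymethoxy)phenol
Product: 7 3,5-bis(methoxymethoxy)-2-(trimethylsilyl)phenyl trifluoromethanesulfonate, via silyl ether 4 (not isolated), via aryllithium 5 (not isolated), via lithium phenoxide 6 (not isolated)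
Conditions: HMDS, THF, 70 °C, then evaporation; n-BuLi, THF, −100 °C; Tf2O, −100 °C → rt
Reagents that add atoms: hexamethyldisilazane, C[Si](C)(C)N[Si](C)(C)C; trifluoromethanesulfonic anhydride, O=S(=O)(OS(=O)(=O)C(F)(F)F)C(F)(F)F
Why: O-Silylation, bromine–lithium exchange at −100 °C, anionic 1,3 oxygen-to-carbon silyl migration (retro-Brook rearrangement) and O-triflation of the resulting phenoxide form the standard sequence to ortho-silylaryl triflates, and the exchange is faster than any acetal-directed ring lithiation at this temperature.

Step 4
Reactants: 8 resorcinol (3 equiv); 9 prenyl bromide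
Product: 10 3-[(3-methylbut-2-en-1-yl)oxy]phenol
Conditions: K2CO3 (1 equiv), acetone, reflux
Reagents that add atoms: none
Why: Williamson ether synthesis with K2CO3 in acetone favours O- over C-alkylation, and a threefold excess of the symmetric diol, removable by aqueous extraction, keeps the bis-ether low.

Step 5
Reactants: 10 3-[(3-methylbut-2-en-1-yl)oxy]phenol
Product: 11 4-(2-methylbut-3-en-2-yl)benzene-1,3-diol
Conditions: PhNEt2, 190 °C, sealed tube, argon
Reagents that add atoms: none
Why: Aromatic Claisen rearrangement ([3,3]-sigmatropic shift with allyl inversion) turns the O-prenyl group into a C-bound 1,1-dimethylallyl group, and because the new bond is made to a fully substituted carbon the shift should go to the open ortho position para to the free hydroxyl and not to the position flanked by both oxygens, while the basic solvent suppresses acid-promoted closure of the new phenol onto the alkene.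

Step 6
Reactants: 11 4-(2-methylbut-3-en-2-yl)benzene-1,3-diol
Product: 12 2,4-bis(methoxymethoxy)-1-(2-methylbut-3-en-2-yl)benzene
Conditions: NaH (2.5 equiv), MOMCl (2.5 equiv), DMF, 0 °C → rt
Reagents that add atoms: chloromethyl methyl ether, COCCl
Why: Double Williamson-type O-alkylation of the sodium bis-phenoxide with the chloromethyl ether protects both hydroxyls as base-stable acetals, the strong base being chosen because one hydroxyl sits next to the quaternary carbon.

Step 7
Reactants: 12 2,4-bis(methoxymethoxy)-1-(2-methylbut-3-en-2-yl)benzene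
Product: 13 1-bromo-2,4-bis(methoxymethoxy)-5-(2-methylbut-3-en-2-yl)benzene
Conditions: NBS (1.05 equiv), MeCN, 0 °C, dark
Reagents that add atoms: N-bromosuccinimide, O=C1CCC(=O)N1Br
Why: Electrophilic aromatic bromination with NBS in acetonitrile should occur at the only ring position that is para to one acetal ether, ortho to the other and not flanked on both sides, and the monosubstituted alkene, which has no allylic hydrogen, is far less nucleophilic than the resorcinol diether ring.

Step 8
Reactants: 13 1-bromo-2,4-bis(methoxymethoxy)-5-(2-methylbut-3-en-2-yl)benzene; 14 dimethyl malonate (1.5 equiv)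
Product: 15 dimethyl 2-[2,4-bis(methoxymethoxy)-5-(2-methylbut-3-en-2-yl)phenyl]malonate
Conditions: Pd(dba)2 (cat.), P(t-Bu)3·HBF4 (cat.), K3PO4, toluene, 80 °C
Reagents that add atoms: none
Why: Pd-catalysed α-arylation of a malonate enolate with a bulky electron-rich phosphine is established for electron-rich ortho-substituted aryl bromides, and the excess of soft enolate should intercept the arylpalladium intermediate before it can add to the hindered terminal alkene.

Step 9
Reactants: 15 dimethyl 2-[2,4-bis(methoxymethoxy)-5-(2-methylbut-3-en-2-yl)phenyl]malonate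
Product: 16 methyl 2-[2,4-bis(methoxymethoxy)-5-(2-methylbut-3-en-2-yl)phenyl]acetate
Conditions: LiCl, H2O, DMSO, 140 °C
Reagents that add atoms: none
Why: Krapcho dealkoxycarbonylation (chloride attack on a methyl ester, decarboxylation, protonation by water) removes one ester under neutral conditions that leave the acetal ethers and the alkene untouched, and it is fast for aryl malonates.

Step 10
Reactants: 16 methyl 2-[2,4-bis(methoxymethoxy)-5-(2-methylbut-3-en-2-yl)phenyl]acetate; 17 methyl formate (excess)
Product: 19 methyl (Z)-2-[2,4-bis(methoxymethoxy)-5-(2-methylbut-3-en-2-yl)phenyl]-3-hydroxyprop-2-enoate, via sodium enolate 18 (not isolated)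
Conditions: NaH, THF, 0 °C → rt; AcOH quench, 0 °C
Reagents that add atoms: none
Why: Crossed Claisen condensation of the arylacetate enolate with the non-enolisable formate is driven by deprotonation of the product, and mild acidification releases the α-formyl ester as its hydrogen-bonded Z enol without loss of the acetal ethers.

Step 11
Reactants: 19 methyl (Z)-2-[2,4-bis(methoxymethoxy)-5-(2-methylbut-3-en-2-yl)phenyl]-3-hydroxyprop-2-enoate; 7 3,5-bis(methoxymethoxy)-2-(trimethylsilyl)phenyl trifluoromethanesulfonate (1.5 equiv)
Product: 22 3-[2,4-bis(methoxymethoxy)-5-(2-methylbut-3-en-2-yl)phenyl]-5,7-bis(methoxymethoxy)-4H-chromen-4-one, via aryne 20 (not isolated), via aryl caesium adduct 21 (not isolated)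
Conditions: CsF (4 equiv), THF, 65 °C, sealed tube
Reagents that add atoms: none
Why: Proposed new method: fluoride removes the trimethylsilyl group of 7 and triflate leaves to give aryne 20; the caesium enolate of 19 adds through its terminal oxygen to the aryne carbon remote from the C5 acetal oxygen, which places the negative charge on the carbon flanked by that oxygen (21), and this carbanion attacks the cis-placed methyl ester and expels methoxide. The closest known reaction type is the fluoride-mediated annulation of arynes with methyl salicylates to xanthones (O-arylation, then intramolecular acyl substitution by the aryl anion), here transferred from a phenoxide to the enolate of a β-oxo ester. Ring C closes in a 6-exo-trig acyl substitution that forms C4–C4a after O1–C8a, and loss of methoxide to give the aromatic 4-pyranone makes the closure irreversible; no stereocentre is formed. Aryne regiochemistry should be secured by the inductive effect of the alkoxy group next to the triple bond, which directs nucleophiles to the distal carbon of 3-alkoxybenzynes. O- over C-arylation is the selectivity at risk, and it should be favoured because the enolate carbon is fully substituted and shielded by the ortho-acetal aryl group, whereas the formyl oxygen is exposed and carries most of the charge in the caesium ion pair in THF. Cyclisation should outrun protonation of the aryl anion because the medium is aprotic and the chelated Z geometry holds the ester next to the carbanion.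

Step 12
Reactants: 22 tetrakis(methoxymethyl) ether of the target
Product: 23 target
Conditions: 3 M HCl (cat.), MeOH, 45 °C
Reagents that add atoms: none
Why: Acid-catalysed acetal exchange with methanol (methoxymethyl ether cleavage) frees all four phenols, the C5 ether next to the carbonyl going fastest, and dilute acid at this temperature should not protonate the monosubstituted alkene of the 1,1-dimethylallyl group.

**Compound list**

1 | phloroglucinol | Oc1cc(O)cc(O)c1 | starting material
2 | 3,5-bis(methoxymethoxy)phenol | COCOc1cc(O)cc(OCOC)c1 | intermediate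
3 | 2-bromo-3,5-bis(methoxymethoxy)phenol | COCOc1cc(O)c(Br)c(OCOC)c1 | intermediate
4 | [2-bromo-3,5-bis(methoxymethoxy)phenoxy]trimethylsilane (silyl ether, not isolated) | COCOc1cc(O[Si](C)(C)C)c(Br)c(OCOC)c1 | intermediate
5 | {2,4-bis(methoxymethoxy)-6-[(trimethylsilyl)oxy]phenyl}lithium (aryllithium, not isolated) | COCOc1cc(O[Si](C)(C)C)c([Li])c(OCOC)c1 | intermediate
6 | lithium 3,5-bis(methoxymethoxy)-2-(trimethylsilyl)phenoxide (not isolated) | COCOc1cc([O-])c([Si](C)(C)C)c(OCOC)c1.[Li+] | intermediate
7 | 3,5-bis(methoxymethoxy)-2-(trimethylsilyl)phenyl trifluoromethanesulfonate | C[Si](C)(C)c1c(OCOC)cc(OCOC)cc1OS(=O)(=O)C(F)(F)F | intermediate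
8 | resorcinol | Oc1cccc(O)c1 | starting material
9 | prenyl bromide (1-bromo-3-methylbut-2-ene) | CC(C)=CCBr | starting material
10 | 3-[(3-methylbut-2-en-1-yl)oxy]phenol | CC(C)=CCOc1cccc(O)c1 | intermediate
11 | 4-(2-methylbut-3-en-2-yl)benzene-1,3-diol | C=CC(C)(C)c1ccc(O)cc1O | intermediate
12 | 2,4-bis(methoxymethoxy)-1-(2-methylbut-3-en-2-yl)benzene | C=CC(C)(C)c1ccc(OCOC)cc1OCOC | intermediate
13 | 1-bromo-2,4-bis(methoxymethoxy)-5-(2-methylbut-3-en-2-yl)benzene | C=CC(C)(C)c1cc(Br)c(OCOC)cc1OCOC | intermediate
14 | dimethyl malonate | COC(=O)CC(=O)OC | starting material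
15 | dimethyl 2-[2,4-bis(methoxymethoxy)-5-(2-methylbut-3-en-2-yl)phenyl]malonate | C=CC(C)(C)c1cc(C(C(=O)OC)C(=O)OC)c(OCOC)cc1OCOC | intermediate
16 | methyl 2-[2,4-bis(methoxymethoxy)-5-(2-methylbut-3-en-2-yl)phenyl]acetate | C=CC(C)(C)c1cc(CC(=O)OC)c(OCOC)cc1OCOC | intermediate
17 | methyl formate | COC=O | starting material
18 | sodium (Z)-2-[2,4-bis(methoxymethoxy)-5-(2-methylbut-3-en-2-yl)phenyl]-3-methoxy-3-oxoprop-1-en-1-olate (sodium enolate, not isolated) | [Na+].[O-]/C=C(/c1cc(C(C)(C)C=C)c(OCOC)cc1OCOC)C(=O)OC | intermediate
19 | methyl (Z)-2-[2,4-bis(methoxymethoxy)-5-(2-methylbut-3-en-2-yl)phenyl]-3-hydroxyprop-2-enoate | O/C=C(/c1cc(C(C)(C)C=C)c(OCOC)cc1OCOC)C(=O)OC | intermediate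
20 | 3,5-bis(methoxymethoxy)benzyne (1,2-didehydro-3,5-bis(methoxymethoxy)benzene, not isolated) | COCOC1=CC(OCOC)=CC#C1 | intermediate
21 | methyl (Z)-2-[2,4-bis(methoxymethoxy)-5-(2-methylbut-3-en-2-yl)phenyl]-3-[2-caesio-3,5-bis(methoxymethoxy)phenoxy]prop-2-enoate (aryl caesium adduct, not isolated) | [Cs]c1c(OCOC)cc(OCOC)cc1O/C=C(/c1cc(C(C)(C)C=C)c(OCOC)cc1OCOC)C(=O)OC | intermediate
22 | 3-[2,4-bis(methoxymethoxy)-5-(2-methylbut-3-en-2-yl)phenyl]-5,7-bis(methoxymethoxy)-4H-chromen-4-one | C=CC(C)(C)c1cc(-c2coc3cc(OCOC)cc(OCOC)c3c2=O)c(OCOC)cc1OCOC | intermediate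
23 | 3-[2,4-dihydroxy-5-(2-methylbut-3-en-2-yl)phenyl]-5,7-dihydroxy-4H-chromen-4-one | C=CC(C)(C)c1cc(-c2coc3cc(O)cc(O)c3c2=O)c(O)cc1O | target

**Count and risks**

Total steps: 12. Longest linear sequence: 9 steps (steps 4–12, from resorcinol); the aryne branch (steps 1–3) joins at step 11.

Most likely to fail:

1. Step 11 (Proposed new method). The ambident enolate may arylate at carbon, after which the aryl anion would add to the formyl group and the aryne would end up inserted into the C–CHO bond. Alternatively the O-arylated aryl anion may be protonated by bifluoride before it reaches the ester, or it may be formed with the ester trans and unable to close. The fallback uses known chemistry, sets out from 16 with 3 as partner, and returns at 22. Ester 16 would be converted with MeNH(OMe)·HCl and i-PrMgCl in THF at −20 °C into the Weinreb amide N-methoxy-N-methyl-2-[2,4-bis(methoxymethoxy)-5-(2-methylbut-3-en-2-yl)phenyl]acetamide F1. Bromophenol 3 would be treated with n-BuLi (2.1 equiv) in THF at −78 °C to give the O,C-dilithio species, which would acylate on F1 to give the deoxybenzoin 2-[2,4-bis(methoxymethoxy)-5-(2-methylbut-3-en-2-yl)phenyl]-1-[2-hydroxy-4,6-bis(methoxymethoxy)phenyl]ethan-1-one F2. Heating F2 with N,N-dimethylformamide dimethyl acetal in toluene at 90 °C should give the enaminone 3-(dimethylamino)-2-[2,4-bis(methoxymethoxy)-5-(2-methylbut-3-en-2-yl)phenyl]-1-[2-hydroxy-4,6-bis(methoxymethoxy)phenyl]prop-2-en-1-one F3, which closes by addition of the phenol and loss of dimethylamine to 22. In this variant C4–C4a comes from aryllithium acylation and C2 from the formamide acetal.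

2. Step 5. The prenyl group may migrate to the position between the two oxygens, ionise off the oxygen, or, once on carbon, rearrange further or be trapped by the neighbouring phenol as a dihydrobenzofuran at the temperature required. The fallback builds the quaternary carbon by enolate arylation instead of a sigmatropic shift, sets out from 8, and returns at 12, replacing steps 4–6. Resorcinol 8 would be protected (NaH, MOMCl, DMF) to 1,3-bis(methoxymethoxy)benzene F4 and brominated (NBS, MeCN, 0 °C) to 1-bromo-2,4-bis(methoxymethoxy)benzene F5. Arylation of isobutyronitrile (NaN(SiMe3)2, Pd(OAc)2, rac-BINAP, toluene, 100 °C) should give 2-[2,4-bis(methoxymethoxy)phenyl]-2-methylpropanenitrile F6. Reduction with i-Bu2AlH in toluene at −78 °C and a buffered tartrate work-up would give 2-[2,4-bis(methoxymethoxy)phenyl]-2-methylpropanal F7. Wittig methylenation (Ph3PCH3Br, t-BuOK, THF, 0 °C) then gives 12.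

3. Step 8. The arylpalladium intermediate may insert the terminal alkene of another molecule (Heck-type oligomerisation), or oxidative addition into the electron-rich, ortho-substituted bromide may be slow and end in protodebromination. The fallback avoids palladium, sets out from 13, and returns at 16, replacing steps 8 and 9. Bromine–lithium exchange on 13 (n-BuLi, THF, −78 °C) and formylation with DMF would give 2,4-bis(methoxymethoxy)-5-(2-methylbut-3-en-2-yl)benzaldehyde F8. Van Leusen reductive cyanation (TosMIC, t-BuOK, DME, −40 °C, then MeOH, reflux) would give 2-[2,4-bis(methoxymethoxy)-5-(2-methylbut-3-en-2-yl)phenyl]acetonitrile F9. Hydrolysis (KOH, EtOH/H2O, reflux) would give 2-[2,4-bis(methoxymethoxy)-5-(2-methylbut-3-en-2-yl)phenyl]acetic acid F10, and methylation (MeI, K2CO3, DMF) gives 16.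

**Further compounds**

F1 | step 11 | N-methoxy-N-methyl-2-[2,4-bis(methoxymethoxy)-5-(2-methylbut-3-en-2-yl)phenyl]acetamide | C=CC(C)(C)c1cc(CC(=O)N(C)OC)c(OCOC)cc1OCOC
F2 | step 11 | 2-[2,4-bis(methoxymethoxy)-5-(2-methylbut-3-en-2-yl)phenyl]-1-[2-hydroxy-4,6-bis(methoxymethoxy)phenyl]ethan-1-one | C=CC(C)(C)c1cc(CC(=O)c2c(O)cc(OCOC)cc2OCOC)c(OCOC)cc1OCOC
F3 | step 11 | 3-(dimethylamino)-2-[2,4-bis(methoxymethoxy)-5-(2-methylbut-3-en-2-yl)phenyl]-1-[2-hydroxy-4,6-bis(methoxymethoxy)phenyl]prop-2-en-1-one (alkene geometry not defined) | C=CC(C)(C)c1cc(C(=CN(C)C)C(=O)c2c(O)cc(OCOC)cc2OCOC)c(OCOC)cc1OCOC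
F4 | step 5 | 1,3-bis(methoxymethoxy)benzene | COCOc1cccc(OCOC)c1
F5 | step 5 | 1-bromo-2,4-bis(methoxymethoxy)benzene | COCOc1ccc(Br)c(OCOC)c1
F6 | step 5 | 2-[2,4-bis(methoxymethoxy)phenyl]-2-methylpropanenitrile | COCOc1ccc(C(C)(C)C#N)c(OCOC)c1
F7 | step 5 | 2-[2,4-bis(methoxymethoxy)phenyl]-2-methylpropanal | COCOc1ccc(C(C)(C)C=O)c(OCOC)c1
F8 | step 8 | 2,4-bis(methoxymethoxy)-5-(2-methylbut-3-en-2-yl)benzaldehyde | C=CC(C)(C)c1cc(C=O)c(OCOC)cc1OCOC
F9 | step 8 | 2-[2,4-bis(methoxymethoxy)-5-(2-methylbut-3-en-2-yl)phenyl]acetonitrile | C=CC(C)(C)c1cc(CC#N)c(OCOC)cc1OCOC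
F10 | step 8 | 2-[2,4-bis(methoxymethoxy)-5-(2-methylbut-3-en-2-yl)phenyl]acetic acid | C=CC(C)(C)c1cc(CC(=O)O)c(OCOC)cc1OCOC
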